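Enough substrate is left over for one more flask, so the set-ups below have to be ranked on paper first.

| flask | substrate | reagent | free catalyst | remark | time |
|---|---|---|---|---|---|
| birch | 0.10 M | 2.5 equiv | 0.05 mol% | run made earlier |  |
| ash | 0.10 M | 2.5 equiv | 0.07 mol% | run made earlier |  |
| elm | 0.10 M | 2.5 equiv | 0.11 mol% | run made earlier |  |
| Friday's | 0.10 M | 2.50 equiv | 0.05 mol% | a single well-mixed tank run continuously and read at steady state, 30 h in it on average |  |
| Sunday's | 0.10 M (fed, over 15.0 h) | 2.50 equiv | 0.05 mol% | all but substrate at the start; substrate goes in evenly over 15.0 h, the run ends at 30 h | 30 h |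
| Tuesday's | 0.10 M | 2.50 equiv (fed, over 15.0 h) | 0.05 mol% | a stirred flask in which reagent is dosed at a steady rate over 15.0 h without added volume, worked up at 30 h | 30 h |
| Saturday's | 0.10 M | 2.50 equiv | 0.05 mol% | a closed flask charged with all of it at once and left for 30 h | 30 h |

| run | time / h | target / % |
|---|---|---|
| birch | 1.50 | 5.1 |
| birch | 5.00 | 11.6 |
| birch | 8.00 | 14.4 |
| birch | 12.0 | 18.9 |
| birch | 20.0 | 24.5 |
| ash | 2.50 | 8.4 |
| ash | 5.00 | 14.3 |
| ash | 8.00 | 19.7 |
| ash | 15.0 | 28.7 |
| ash | 30.0 | 39.5 |
| elm | 2.50 | 13.7 |
| elm | 8.00 | 28.5 |
| elm | 15.0 | 41.2 |
| elm | 20.0 | 47.8 |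
| elm | 30.0 | 57.6 |

(standard deviation of a reading: 0.5 percentage points)

- the stated concentrations are those of everything mixed, before any reaction; amounts are the same in each set-up
- the feed brings no volume worth counting
- the earlier runs were made in a closed, stirred flask

- the set-up with the highest amount of target at the outlet or at the end, in percent of the substrate put in ("none" if the first two lie within 2 percentage points) (Friday's / Sunday's / Tuesday's / Saturday's / none)
- amount of target at the outlet or at the end, in percent of the substrate put in, Friday's
- amount of target at the outlet or at the end, in percent of the substrate put in, Sunday's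
- amount of target at the outlet or at the end, in percent of the substrate put in, Tuesday's
- amount of target at the outlet or at the end, in percent of the substrate put in, Saturday's

Two chemists read the same runs and use the same measure. From the ash run at 30.0 h, scaled down to a loading of 0.05 mol%, they get 0.359. This is the exposure: the natural log of one over the fraction of substrate not turned to target, scaled in proportion to catalyst loading. The elm run, scaled the same way, reads 0.390. With the ash figure, Saturday's should reach about 30.2%.

The first chemist says the catalyst ages by the clock. At 8.00 h, exposure per unit of loading in the elm run is 0.981 of that in the birch run, so this chemist reads the loss as a matter of hours and expects whatever comes in late to meet a weak catalyst.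

The second chemist says the catalyst wears with use. At that hour, target per catalyst (the turnover number so far) in the elm run is 0.900 of the birch figure. Birch, ash and elm each carried 2.5 equiv of reagent, so none of these runs varies the catalyst's contact with reagent. On this view, my own reckoning puts Sunday's and Tuesday's near 0.359 in exposure, and Tuesday's may pass it.

The forecast takes the first side: 26% for Friday's, 20% for Sunday's, 20.5% for Tuesday's and 30.5% for Saturday's, with Saturday's on top. Of Tuesday's it says “the early active period is wasted”.

The simulation gives 22.7% for Friday's, 28.3% for Sunday's, 33.1% for Tuesday's and 29.0% for Saturday's, so Tuesday's comes first and the dispute goes to the second chemist.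

    substrate + free catalyst → catalyst intermediate A (k = 313 L mol⁻¹ min⁻¹)
    reagent + catalyst intermediate A ⇌ catalyst intermediate B (K = 11.0 L mol⁻¹, k = 37.0 L mol⁻¹ min⁻¹)
    catalyst intermediate B ⇌ released group + catalyst intermediate C (K = 0.0250 M, k = 3.21 min⁻¹)
    catalyst intermediate C → free catalyst + target (k = 5.19 min⁻¹)
    reagent + catalyst intermediate C → spent catalyst (k = 0.0213 L mol⁻¹ min⁻¹)
    target ⇌ isomer of the product (K = 0.440, k = 0.0134 min⁻¹)

The clock view keeps the flask charged at once, where Saturday's 29.0% stands near the forecast's 30.5%. Tuesday's ends with 52.4% of its substrate still unused. Tuesday's exposure is 0.403, more than the 0.359 read from the ash run, by a factor of 1.12. Sunday's, at 28.3%, has an exposure of 0.333, which is 0.928 of 0.359.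

The runs are simulated on assumed constants, and the scatter is random.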